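**Plan**
- Retrosynthesis: after removal of the two MOM ethers on O5 and O7, ring C is cut at two bonds, C4–C4a and O1–C8a. This gives an aryne of ring A (C4a≡C8a, with the C5 and C7 oxygens and the C8 prenyl group in place) and the alkoxide of an (S)-3-aryl-3-hydroxypropanoic Weinreb amide (O1, C2, C3, C4).
- Forward: ring A is taken from phloroglucinol and dressed (bis-MOM ether, ortho-C-prenylation, carbamate-directed silylation, triflation) to a 2-silylaryl triflate; the chain comes from a β-keto ester. The halves are joined in one flask: O1–C8a forms first (alkoxide adds to the aryne), then ring C closes by attack of the C4a carbanion on the amide carbon C4.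
- Enabling feature: in ring A, O1 (on C8a) and C4 (on C4a) are ortho neighbours and C5 next to C4a bears oxygen. This is the pattern left by O-attack on a 3-alkoxyaryne followed by acyl capture. C8 next to C8a already carries the prenyl group, so no 6- versus 8-prenyl choice arises.
- Stereochemistry: C2 is set by Noyori asymmetric transfer hydrogenation of the keto ester and carried through with retention. The C2–O1 bond of the target is the C–O bond of that alcohol and is never broken (no inversion step, no acid on the ionisable 4-methoxybenzylic ether before the ring exists).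
- Mild acidic methanolysis of the MOM ethers finishes the route.

Key step: step 8

Remark: phloroglucinol and methyl 3-(4-methoxyphenyl)-3-oxopropanoate are taken as commercial. Flavanone numbering (O1, C2, C3, C4, C4a, C5 to C8, C8a) is used for the corresponding atoms of all precursors. The anionic intermediates of step 8 are drawn as sodium salts.

**Step 1**
Reactants: 1 phloroglucinol (benzene-1,3,5-triol)
Product: 2 3,5-bis(methoxymethoxy)phenol
Conditions: MOMCl (2.0 equiv), iPr2NEt, THF, 0 °C → rt; chromatography
Reagents that add atoms: chloromethyl methyl ether (MOMCl), COCCl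
Why: Williamson-type O-alkylation of the phenol with the α-chloro ether; with two equivalents the bis-ether should be the main component of the statistical mixture and is separable from the mono- and tris-ethers by polarity.

**Step 2**
Reactants: 2 3,5-bis(methoxymethoxy)phenol
Product: 4 3,5-bis(methoxymethoxy)-2-(3-methylbut-2-en-1-yl)phenol, via sodium phenoxide 3 (not isolated)
Conditions: NaH, toluene, 0 °C; prenyl bromide, rt
Reagents that add atoms: prenyl bromide (1-bromo-3-methylbut-2-ene), CC(C)=CCBr
Why: ortho-C-alkylation of a phenoxide: in toluene the tight sodium ion pair should deliver the allylic bromide to a carbon ortho to oxygen (both ortho carbons are equivalent), while the para carbon is screened by two MOM ethers and O-alkylation is disfavoured in the non-polar medium.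

**Step 3**
Reactants: 4 3,5-bis(methoxymethoxy)-2-(3-methylbut-2-en-1-yl)phenol
Product: 5 3,5-bis(methoxymethoxy)-2-(3-methylbut-2-en-1-yl)phenyl N-isopropylcarbamate
Conditions: iPrNCO, Et3N (cat.), CH2Cl2, rt
Reagents that add atoms: isopropyl isocyanate, CC(C)N=C=O
Why: amine-catalysed addition of the phenol O–H across the isocyanate (carbamoylation) should be clean and installs a strong ortho-directing group that can later be removed under mild base.

**Step 4**
Reactants: 5 3,5-bis(methoxymethoxy)-2-(3-methylbut-2-en-1-yl)phenyl N-isopropylcarbamate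
Product: 9 3,5-bis(methoxymethoxy)-2-(3-methylbut-2-en-1-yl)-6-(trimethylsilyl)phenyl N-isopropylcarbamate, via N-silyl carbamate 6 (not isolated), via aryllithium 7 (not isolated), via bis-silyl carbamate 8 (not isolated)
Conditions: TBSOTf (1.05 equiv), TMEDA, Et2O, 0 °C → rt; n-BuLi, TMEDA, −78 °C; TMSCl, −78 °C → rt; brief cold aq. NaHSO4 wash
Reagents that add atoms: chlorotrimethylsilane (TMSCl), C[Si](C)(C)Cl
Why: directed ortho-metalation: after in-situ N-silylation the carbamate and the MOM ether on C5 cooperatively direct n-BuLi/TMEDA to the one ring C–H between them (C4a), which at −78 °C should be lithiated faster than C6 or the benzylic-allylic CH2, TMSCl traps the aryllithium, and the N–Si bond is hydrolysed on work-up.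

**Step 5**
Reactants: 9 3,5-bis(methoxymethoxy)-2-(3-methylbut-2-en-1-yl)-6-(trimethylsilyl)phenyl N-isopropylcarbamate
Product: 11 3,5-bis(methoxymethoxy)-2-(3-methylbut-2-en-1-yl)-6-(trimethylsilyl)phenyl trifluoromethanesulfonate, via phenoxide salt 10 (not isolated)
Conditions: Et2NH, DBU, MeCN, 40 °C; then PhNTf2, rt
Reagents that add atoms: N-phenylbis(trifluoromethanesulfonimide) (PhNTf2), O=S(=O)(N(c1ccccc1)S(=O)(=O)C(F)(F)F)C(F)(F)F
Why: base-induced β-elimination (E1cB) of the N–H carbamate releases the phenoxide and isopropyl isocyanate (scavenged by Et2NH), and the phenoxide is O-sulfonylated in the same flask by PhNTf2, the established way to turn ortho-silylaryl carbamates into 2-silylaryl triflates.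

**Step 6**
Reactants: 12 methyl 3-(4-methoxyphenyl)-3-oxopropanoate
Product: 13 methyl (S)-3-hydroxy-3-(4-methoxyphenyl)propanoate
Conditions: RuCl(p-cymene)[(S,S)-TsDPEN] (1 mol %), HCO2H/Et3N (5:2), rt
Reagents that add atoms: none
Why: Noyori asymmetric transfer hydrogenation of the aryl ketone: the (S,S)-diamine ruthenium hydride transfers hydride to the carbonyl face fixed by the CH/π contact between the arene ligand and the anisyl ring, which by analogy with acetophenones and benzoylacetates should give the (S)-benzylic alcohol.

**Step 7**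
Reactants: 13 methyl (S)-3-hydroxy-3-(4-methoxyphenyl)propanoate
Product: 14 (S)-3-hydroxy-N-methoxy-3-(4-methoxyphenyl)-N-methylpropanamide
Conditions: MeNHOMe·HCl, iPrMgCl, THF, −20 → 0 °C
Reagents that add atoms: N,O-dimethylhydroxylamine hydrochloride, CNOC.Cl
Why: Weinreb amidation of the ester with the chloromagnesium amide formed in situ; the free hydroxyl is only deprotonated (extra equivalent of iPrMgCl) and the stereocentre, which is not acidic, is untouched.

**Step 8**
Reactants: 14 (S)-3-hydroxy-N-methoxy-3-(4-methoxyphenyl)-N-methylpropanamide; 11 3,5-bis(methoxymethoxy)-2-(3-methylbut-2-en-1-yl)-6-(trimethylsilyl)phenyl trifluoromethanesulfonate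
Product: 19 (2S)-5,7-bis(methoxymethoxy)-2-(4-methoxyphenyl)-8-(3-methylbut-2-en-1-yl)chroman-4-one, via sodium alkoxide 15 (not isolated), via aryne 16 (not isolated), via aryl anion 17 (not isolated), via hemiaminal alkoxide 18 (not isolated)
Conditions: 14 (1.3 equiv), NaH (1.25 equiv), THF, 0 °C; CsF, 18-crown-6, slow addition of 11, −20 °C → rt; AcOH, −20 °C, then pH 7 buffer
Reagents that add atoms: none
Why: Proposed new method: fluoride removes the silyl group of 11 and triflate departs to give aryne 16, alkoxide 15 adds through oxygen to C8a, and the carbanion 17 thereby formed at C4a attacks the tethered Weinreb carbonyl (6-exo-trig), forming C4–C4a and ring C and leaving the ketone masked as adduct 18 until the acidic quench. The closest known reaction type is the addition of ortho-hydroxyaryl esters (salicylates) to arynes with intramolecular acyl capture to give xanthones, together with the related insertion of arynes into the C–O bond of carboxylic acids; the use of an aliphatic β-hydroxy amide as the O-nucleophile/acyl acceptor pair is the new element. No lasting stereocentre is created: C2 comes from 14 with retention because none of its bonds is broken, and the hemiaminal centre at C4 in 18 is lost on work-up. The step needs O-attack at C8a and not at C4a; the inductively withdrawing MOM-oxy group on C5 distorts the aryne so that the distal carbon C8a is the electrophilic one and the charge develops at C4a next to oxygen, as in 3-alkoxybenzynes, and this electronic bias is expected to outweigh the steric effect of the C8 prenyl group. It also needs acyl capture to be faster than protonation of 17, which the absence of O–H donors (alkoxide pre-formed with NaH, anhydrous CsF/18-crown-6 in THF) and the six-membered transition state should secure. The amide is chosen over the ester because its enolate is a poor leaving group for retro-aldol cleavage of 15, its methylene is less acidic toward 17, and adduct 18 keeps the base-sensitive flavanone (β-elimination across O1–C2 would racemise C2) out of the basic medium.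

**Step 9**
Reactants: 19 (2S)-5,7-bis(methoxymethoxy)-2-(4-methoxyphenyl)-8-(3-methylbut-2-en-1-yl)chroman-4-one
Product: 20 (2S)-5,7-dihydroxy-2-(4-methoxyphenyl)-8-(3-methylbut-2-en-1-yl)chroman-4-one (CID45272659)
Conditions: HCl (3 M in MeOH), 40 °C
Reagents that add atoms: none
Why: acid-catalysed methanolysis of the two MOM acetals (released as formaldehyde dimethyl acetal) is standard for prenylated flavanones; the aryl methyl ether, the prenyl group and C2 should survive these mild conditions, and the target is reached.

**Compound list**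
1 | phloroglucinol (benzene-1,3,5-triol) | Oc1cc(O)cc(O)c1 | starting material
2 | 3,5-bis(methoxymethoxy)phenol | COCOc1cc(O)cc(OCOC)c1 | intermediate
3 | sodium 3,5-bis(methoxymethoxy)phenoxide | COCOc1cc([O-])cc(OCOC)c1.[Na+] | intermediate
4 | 3,5-bis(methoxymethoxy)-2-(3-methylbut-2-en-1-yl)phenol | COCOc1cc(O)c(CC=C(C)C)c(OCOC)c1 | intermediate
5 | 3,5-bis(methoxymethoxy)-2-(3-methylbut-2-en-1-yl)phenyl N-isopropylcarbamate | CC(C)NC(=O)Oc1cc(OCOC)cc(OCOC)c1CC=C(C)C | intermediate
6 | N-(tert-butyldimethylsilyl) derivative of carbamate 5 | CC(C)N([Si](C)(C)C(C)(C)C)C(=O)Oc1cc(OCOC)cc(OCOC)c1CC=C(C)C | intermediate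
7 | aryllithium from 6, lithiated at the ring carbon between the carbamate and a MOM ether (C4a) | CC(C)N([Si](C)(C)C(C)(C)C)C(=O)Oc1c([Li])c(OCOC)cc(OCOC)c1CC=C(C)C | intermediate
8 | N-(tert-butyldimethylsilyl) derivative of carbamate 9 (C-trimethylsilylated) | CC(C)N([Si](C)(C)C(C)(C)C)C(=O)Oc1c([Si](C)(C)C)c(OCOC)cc(OCOC)c1CC=C(C)C | intermediate
9 | 3,5-bis(methoxymethoxy)-2-(3-methylbut-2-en-1-yl)-6-(trimethylsilyl)phenyl N-isopropylcarbamate | CC(C)NC(=O)Oc1c([Si](C)(C)C)c(OCOC)cc(OCOC)c1CC=C(C)C | intermediate
10 | DBU-H salt of 3,5-bis(methoxymethoxy)-2-(3-methylbut-2-en-1-yl)-6-(trimethylsilyl)phenoxide | COCOc1cc(OCOC)c([Si](C)(C)C)c([O-])c1CC=C(C)C.C1CCC2=[NH+]CCCN2CC1 | intermediate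
11 | 3,5-bis(methoxymethoxy)-2-(3-methylbut-2-en-1-yl)-6-(trimethylsilyl)phenyl trifluoromethanesulfonate | COCOc1cc(OCOC)c([Si](C)(C)C)c(OS(=O)(=O)C(F)(F)F)c1CC=C(C)C | intermediate
12 | methyl 3-(4-methoxyphenyl)-3-oxopropanoate | COC(=O)CC(=O)c1ccc(OC)cc1 | starting material
13 | methyl (S)-3-hydroxy-3-(4-methoxyphenyl)propanoate | COc1ccc([C@@H](O)CC(=O)OC)cc1 | intermediate
14 | (S)-3-hydroxy-N-methoxy-3-(4-methoxyphenyl)-N-methylpropanamide | COc1ccc([C@@H](O)CC(=O)N(C)OC)cc1 | intermediate
15 | sodium alkoxide of 14 | COc1ccc([C@@H]([O-])CC(=O)N(C)OC)cc1.[Na+] | intermediate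
16 | 1,2-didehydro-4,6-bis(methoxymethoxy)-3-(3-methylbut-2-en-1-yl)benzene (aryne, C4a≡C8a) | COCOC1=C(CC=C(C)C)C#CC(OCOC)=C1 | intermediate
17 | sodium aryl anion (charge at C4a) of (S)-3-[3,5-bis(methoxymethoxy)-2-(3-methylbut-2-en-1-yl)phenoxy]-N-methoxy-3-(4-methoxyphenyl)-N-methylpropanamide | COc1ccc([C@@H](Oc2c(CC=C(C)C)c(OCOC)cc(OCOC)[c-]2)CC(=O)N(C)OC)cc1.[Na+] | intermediate
18 | sodium (2S)-4-[methoxy(methyl)amino]-5,7-bis(methoxymethoxy)-2-(4-methoxyphenyl)-8-(3-methylbut-2-en-1-yl)chroman-4-olate (C4 configuration undefined) | COc1ccc([C@@H]2CC([O-])(N(C)OC)c3c(OCOC)cc(OCOC)c(CC=C(C)C)c3O2)cc1.[Na+] | intermediate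
19 | (2S)-5,7-bis(methoxymethoxy)-2-(4-methoxyphenyl)-8-(3-methylbut-2-en-1-yl)chroman-4-one | COc1ccc([C@@H]2CC(=O)c3c(OCOC)cc(OCOC)c(CC=C(C)C)c3O2)cc1 | intermediate
20 | (2S)-5,7-dihydroxy-2-(4-methoxyphenyl)-8-(3-methylbut-2-en-1-yl)chroman-4-one | COc1ccc([C@@H]2CC(=O)c3c(O)cc(O)c(CC=C(C)C)c3O2)cc1 | target

Total step count: 9. Longest linear sequence: 7 steps (steps 1, 2, 3, 4, 5, 8, 9).

**Steps most likely to fail**

Step 8 (the proposed new method). Three processes may defeat it: proton transfer to the aryl anion (from the C3 methylene or adventitious water) before it reaches the amide carbonyl, addition of the alkoxide to the wrong aryne carbon because C8a is flanked by the prenyl group, and retro-aldol fragmentation of the alkoxide. The fallback uses known chemistry and closes ring C by electrophilic instead of anionic acylation. It sets out from phenol 4, with the alcohol partner made from 12, and returns to the route at 19. Keto ester 12 would be reduced with the enantiomeric catalyst RuCl(p-cymene)[(R,R)-TsDPEN] in HCO2H/Et3N to methyl (R)-3-hydroxy-3-(4-methoxyphenyl)propanoate F1. Mitsunobu etherification of 4 with F1 (PPh3, DIAD, toluene, 0 °C) should give, with inversion, methyl (S)-3-[3,5-bis(methoxymethoxy)-2-(3-methylbut-2-en-1-yl)phenoxy]-3-(4-methoxyphenyl)propanoate F2. Saponification (LiOH, THF/H2O) should give (S)-3-[3,5-bis(methoxymethoxy)-2-(3-methylbut-2-en-1-yl)phenoxy]-3-(4-methoxyphenyl)propanoic acid F3. Intramolecular Friedel–Crafts acylation of F3 through its mixed trifluoroacetic anhydride (TFAA, CH2Cl2, 0 °C) can only occur at the single free carbon ortho to the ether oxygen and should give 19; any MOM loss there is harmless because step 9 removes both groups. The weakness of this fallback is possible erosion of configuration at the 4-methoxybenzylic carbon in the Mitsunobu and acylation steps.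

Step 4. Deprotonation may occur at the benzylic-allylic CH2 of the prenyl group or at C6 between the two MOM ethers instead of at C4a, and the silyl triflate may attack a MOM acetal. The fallback changes the order so that silicon is introduced before the prenyl group. It sets out from 2 and returns at 11. Carbamoylation of 2 (iPrNCO, Et3N) should give 3,5-bis(methoxymethoxy)phenyl N-isopropylcarbamate F4. Directed ortho-metalation and silylation under the conditions of step 4 should give 3,5-bis(methoxymethoxy)-2-(trimethylsilyl)phenyl N-isopropylcarbamate F5. Carbamate cleavage (Et2NH, DBU, MeCN) should give 3,5-bis(methoxymethoxy)-2-(trimethylsilyl)phenol F6. ortho-C-Prenylation of its sodium phenoxide (NaH, toluene, prenyl bromide) at the one free ortho carbon should give 3,5-bis(methoxymethoxy)-2-(3-methylbut-2-en-1-yl)-6-(trimethylsilyl)phenol F7, and triflation (PhNTf2, DBU, MeCN) should give 11.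

Step 2. O-alkylation, alkylation at the carbon para to the phenoxide oxygen and a second alkylation may compete with the desired ortho-C-alkylation. The fallback replaces direct C-alkylation by O-allylation and sigmatropic rearrangement. It sets out from 2 and returns at 4. O-Alkylation of 2 with methyl 2-methylbut-3-en-2-yl carbonate and the zerovalent palladium complex Pd(PPh3)4 (THF, 0 °C) should give the tertiary allyl ether 1,3-bis(methoxymethoxy)-5-[(2-methylbut-3-en-2-yl)oxy]benzene F8. Aromatic Claisen rearrangement of F8 (N,N-diethylaniline, 130 °C) can deliver the allyl unit only to an ortho carbon and with allylic transposition, which turns the 1,1-dimethylallyl group into the prenyl group of 4.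

Further compounds
F1 | step 8 | methyl (R)-3-hydroxy-3-(4-methoxyphenyl)propanoate | COc1ccc([C@H](O)CC(=O)OC)cc1
F2 | step 8 | methyl (S)-3-[3,5-bis(methoxymethoxy)-2-(3-methylbut-2-en-1-yl)phenoxy]-3-(4-methoxyphenyl)propanoate | COc1ccc([C@@H](Oc2cc(OCOC)cc(OCOC)c2CC=C(C)C)CC(=O)OC)cc1
F3 | step 8 | (S)-3-[3,5-bis(methoxymethoxy)-2-(3-methylbut-2-en-1-yl)phenoxy]-3-(4-methoxyphenyl)propanoic acid | COc1ccc([C@@H](Oc2cc(OCOC)cc(OCOC)c2CC=C(C)C)CC(=O)O)cc1
F4 | step 4 | 3,5-bis(methoxymethoxy)phenyl N-isopropylcarbamate | CC(C)NC(=O)Oc1cc(OCOC)cc(OCOC)c1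
F5 | step 4 | 3,5-bis(methoxymethoxy)-2-(trimethylsilyl)phenyl N-isopropylcarbamate | CC(C)NC(=O)Oc1cc(OCOC)cc(OCOC)c1[Si](C)(C)C
F6 | step 4 | 3,5-bis(methoxymethoxy)-2-(trimethylsilyl)phenol | COCOc1cc(O)c([Si](C)(C)C)c(OCOC)c1
F7 | step 4 | 3,5-bis(methoxymethoxy)-2-(3-methylbut-2-en-1-yl)-6-(trimethylsilyl)phenol | COCOc1cc(OCOC)c([Si](C)(C)C)c(O)c1CC=C(C)C
F8 | step 2 | 1,3-bis(methoxymethoxy)-5-[(2-methylbut-3-en-2-yl)oxy]benzene | C=CC(C)(C)Oc1cc(OCOC)cc(OCOC)c1
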